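**Retrosynthetic overview** (chain numbering of acid 18: C1 = CO2H … C14 = CHPh)
1. Target 19 ⇐ linear hexaenoic acid 18 by one intramolecular Diels–Alder reaction (diene C7–C10, dienophile C2=C3, Z-alkene C4=C5 in the three-atom tether). The five-membered and six-membered rings close together and four of the five stereocentres are set there.
2. 18 ⇐ Z-alkenyl iodide 14 + (E)-3-iodo-2-methylacrylic acid 15 (C3–C4 Suzuki–Miyaura bond); 18 is made and cyclised in the same flask with the acid unprotected.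
3. 14 ⇐ aldehyde 12 (Zhao iodo-olefination sets 4Z) ⇐ alcohol 11.
4. The tetraene of 11 ⇐ Roche aldehyde 3 by three E-selective formyl-ylide Wittig homologations (4, 6, 4) and one benzylphosphonate olefination (9).
5. The C6 stereocentre, the only one carried in, ⇐ (R)-Roche ester 1.

Assumption: CNP0103503.1 is taken as exactly the stereoisomer of the given SMILES, and ylide 6 and iodo acid 15 are taken as catalogue chemicals (otherwise one to two steps from propyltriphenylphosphonium bromide and from diethyl methylmalonate).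

**Route**

Step 1
Reactants: 1 methyl (2R)-3-hydroxy-2-methylpropanoate
Product: 2 methyl (2R)-3-[(tert-butyldimethylsilyl)oxy]-2-methylpropanoate
Conditions: TBSCl, imidazole, CH2Cl2, 0 °C to rt
Reagents that add atoms: tert-butyl(chloro)dimethylsilane, CC(C)(C)[Si](C)(C)Cl
Why: Imidazole-mediated silylation of the primary alcohol masks the C5 oxygen for the reduction and olefination steps and does not touch the stereocentre.

Step 2
Reactants: 2 methyl (2R)-3-[(tert-butyldimethylsilyl)oxy]-2-methylpropanoate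
Product: 3 (2R)-3-[(tert-butyldimethylsilyl)oxy]-2-methylpropanal
Conditions: i-Bu2AlH (1.1 equiv), CH2Cl2, −78 °C; MeOH, aq. KNaC4H4O6; used crude
Reagents that add atoms: none
Why: Partial ester reduction with i-Bu2AlH stops at the aluminium hemiacetal at −78 °C, and the cold neutral work-up delivers the aldehyde without epimerising the α-stereocentre.

Step 3
Reactants: 3 (2R)-3-[(tert-butyldimethylsilyl)oxy]-2-methylpropanal; 4 2-(triphenylphosphoranylidene)propanal
Product: 5 (2E,4S)-5-[(tert-butyldimethylsilyl)oxy]-2,4-dimethylpent-2-enal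
Conditions: toluene, 90 °C, 16 h
Reagents that add atoms: none
Why: Wittig olefination with the stabilised formyl ylide is neutral and E-selective (formyl trans to the chain), so the 7E alkene forms without loss of configuration at C6.

Step 4
Reactants: 5 (2E,4S)-5-[(tert-butyldimethylsilyl)oxy]-2,4-dimethylpent-2-enal; 6 2-(triphenylphosphoranylidene)butanal
Product: 7 (2E,4E,6S)-7-[(tert-butyldimethylsilyl)oxy]-2-ethyl-4,6-dimethylhepta-2,4-dienal
Conditions: toluene, 110 °C, 36 h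
Reagents that add atoms: none
Why: A second stabilised Wittig olefination puts the formyl group trans to the chain and so fixes the 9E geometry that later decides the configuration of the ethyl-bearing quaternary carbon, while the α-ethyl product is too hindered to react on.

Step 5
Reactants: 7 (2E,4E,6S)-7-[(tert-butyldimethylsilyl)oxy]-2-ethyl-4,6-dimethylhepta-2,4-dienal; 4 2-(triphenylphosphoranylidene)propanal
Product: 8 (2E,4E,6E,8S)-9-[(tert-butyldimethylsilyl)oxy]-4-ethyl-2,6,8-trimethylnona-2,4,6-trienal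
Conditions: 4 (1.3 equiv), toluene, 110 °C, 48 h, BHT, stopped at about 85% conversion
Reagents that add atoms: none
Why: The third stabilised Wittig olefination sets the 11E alkene by the same thermodynamic preference, and limiting the ylide keeps the less electrophilic trienal product from being homologated again.

Step 6
Reactants: 8 (2E,4E,6E,8S)-9-[(tert-butyldimethylsilyl)oxy]-4-ethyl-2,6,8-trimethylnona-2,4,6-trienal; 9 diethyl benzylphosphonate
Product: 11 (2S,3E,5E,7E,9E)-6-ethyl-2,4,8-trimethyl-10-phenyldeca-3,5,7,9-tetraen-1-ol, via tetraenyl TBS ether 10 (not isolated)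
Conditions: 9, NaN(SiMe3)2, THF, −78 °C to 0 °C; then Bu4NF, 0 °C to rt; amber glassware
Reagents that add atoms: none
Why: Horner–Wadsworth–Emmons olefination with the benzylphosphonate anion gives the E-styryl terminus (13E), and fluoride added to the same flask cleaves the primary silyl ether through Si–F bond formation without touching the tetraene.

Step 7
Reactants: 11 (2S,3E,5E,7E,9E)-6-ethyl-2,4,8-trimethyl-10-phenyldeca-3,5,7,9-tetraen-1-ol
Product: 12 (2S,3E,5E,7E,9E)-6-ethyl-2,4,8-trimethyl-10-phenyldeca-3,5,7,9-tetraenal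
Conditions: Dess–Martin periodinane, NaHCO3, CH2Cl2, 0 °C, 30 min; used crude at once
Reagents that add atoms: none
Why: Buffered Dess–Martin oxidation is fast and non-enolising, so the α-methyl β,γ-unsaturated aldehyde forms without epimerisation at C6 or migration of the C7 alkene into conjugation.

Step 8
Reactants: 12 (2S,3E,5E,7E,9E)-6-ethyl-2,4,8-trimethyl-10-phenyldeca-3,5,7,9-tetraenal; 13 ethyltriphenylphosphonium iodide
Product: 14 [(1E,3E,5E,7E,9S,10Z)-5-ethyl-11-iodo-3,7,9-trimethyldodeca-1,3,5,7,10-pentaen-1-yl]benzene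
Conditions: 13, n-BuLi, THF, rt; I2, −78 °C; NaN(SiMe3)2, −20 °C; then 12, −78 °C to −20 °C
Reagents that add atoms: iodine, II
Why: The Zhao variant of the Stork–Zhao Wittig olefination adds the α-iodo ylide under kinetic control at −78 °C and gives the (Z)-2-iodoalkene with iodine cis to C6, the geometry the tether alkene needs, at a temperature where the α-stereocentre of 12 survives.

Step 9
Reactants: 14 [(1E,3E,5E,7E,9S,10Z)-5-ethyl-11-iodo-3,7,9-trimethyldodeca-1,3,5,7,10-pentaen-1-yl]benzene; 15 (2E)-3-iodo-2-methylprop-2-enoic acid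
Product: 19 (1R,3aR,4R,5S,7aS)-5-ethyl-1,3,4,7-tetramethyl-5-[(1E,3E)-2-methyl-4-phenylbuta-1,3-dien-1-yl]-3a,4,5,7a-tetrahydro-1H-indene-4-carboxylic acid, via alkenyllithium 16 (not isolated), via alkenyl pinacol boronate 17 (not isolated), via linear hexaenoic acid 18 (not isolated)
Conditions: t-BuLi (2.0 equiv), Et2O, −78 °C; i-PrOBpin, −78 °C to 0 °C; then 15, Pd(dppf)Cl2 (5 mol %), aq. K3PO4, THF, 40 °C; then aq. KHSO4 to pH 3, toluene, BHT, 80 °C, 12 h
Reagents that add atoms: none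
Why: Iodine–lithium exchange, borylation and Suzuki–Miyaura coupling all proceed with retention to give the (2E,4Z)-dienoic acid, and the intramolecular Diels–Alder reaction then closes both rings through the transition state with CO2H endo, the tether exo and C6–H eclipsing the C8 methyl (allylic 1,3-strain), which sets C7a (S) and C3a (R) trans-fused, C4 (R) from the 2E dienophile and C5 (S) from the 9E diene, all relative to the C6 methyl centre that becomes C1 (R).

**Compound list**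

1 | methyl (2R)-3-hydroxy-2-methylpropanoate ((R)-Roche ester) | COC(=O)[C@H](C)CO | starting material
2 | methyl (2R)-3-[(tert-butyldimethylsilyl)oxy]-2-methylpropanoate | COC(=O)[C@H](C)CO[Si](C)(C)C(C)(C)C | intermediate
3 | (2R)-3-[(tert-butyldimethylsilyl)oxy]-2-methylpropanal | O=C[C@H](C)CO[Si](C)(C)C(C)(C)C | intermediate
4 | 2-(triphenylphosphoranylidene)propanal | CC(C=O)=P(c1ccccc1)(c1ccccc1)c1ccccc1 | starting material
5 | (2E,4S)-5-[(tert-butyldimethylsilyl)oxy]-2,4-dimethylpent-2-enal | O=C/C(C)=C/[C@H](C)CO[Si](C)(C)C(C)(C)C | intermediate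
6 | 2-(triphenylphosphoranylidene)butanal | CCC(C=O)=P(c1ccccc1)(c1ccccc1)c1ccccc1 | starting material
7 | (2E,4E,6S)-7-[(tert-butyldimethylsilyl)oxy]-2-ethyl-4,6-dimethylhepta-2,4-dienal | O=C/C(CC)=C/C(C)=C/[C@H](C)CO[Si](C)(C)C(C)(C)C | intermediate
8 | (2E,4E,6E,8S)-9-[(tert-butyldimethylsilyl)oxy]-4-ethyl-2,6,8-trimethylnona-2,4,6-trienal | O=C/C(C)=C/C(CC)=C/C(C)=C/[C@H](C)CO[Si](C)(C)C(C)(C)C | intermediate
9 | diethyl benzylphosphonate | CCOP(=O)(Cc1ccccc1)OCC | starting material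
10 | tert-butyl{[(2S,3E,5E,7E,9E)-6-ethyl-2,4,8-trimethyl-10-phenyldeca-3,5,7,9-tetraen-1-yl]oxy}dimethylsilane | c1ccccc1/C=C/C(C)=C/C(CC)=C/C(C)=C/[C@H](C)CO[Si](C)(C)C(C)(C)C | intermediate (not isolated)
11 | (2S,3E,5E,7E,9E)-6-ethyl-2,4,8-trimethyl-10-phenyldeca-3,5,7,9-tetraen-1-ol | c1ccccc1/C=C/C(C)=C/C(CC)=C/C(C)=C/[C@H](C)CO | intermediate
12 | (2S,3E,5E,7E,9E)-6-ethyl-2,4,8-trimethyl-10-phenyldeca-3,5,7,9-tetraenal | c1ccccc1/C=C/C(C)=C/C(CC)=C/C(C)=C/[C@H](C)C=O | intermediate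
13 | ethyltriphenylphosphonium iodide | CC[P+](c1ccccc1)(c1ccccc1)c1ccccc1.[I-] | starting material
14 | [(1E,3E,5E,7E,9S,10Z)-5-ethyl-11-iodo-3,7,9-trimethyldodeca-1,3,5,7,10-pentaen-1-yl]benzene (iodine cis to the CH(CH3) carbon) | c1ccccc1/C=C/C(C)=C/C(CC)=C/C(C)=C/[C@H](C)/C=C(C)\I | intermediate
15 | (2E)-3-iodo-2-methylprop-2-enoic acid | OC(=O)/C(C)=C/I | starting material
16 | [(2E,4R,5E,7E,9E,11E)-8-ethyl-4,6,10-trimethyl-12-phenyldodeca-2,5,7,9,11-pentaen-2-yl]lithium (Li in place of the iodine of 14, geometry kept) | c1ccccc1/C=C/C(C)=C/C(CC)=C/C(C)=C/[C@H](C)/C=C(C)\[Li] | intermediate (not isolated)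
17 | 2-[(2E,4R,5E,7E,9E,11E)-8-ethyl-4,6,10-trimethyl-12-phenyldodeca-2,5,7,9,11-pentaen-2-yl]-4,4,5,5-tetramethyl-1,3,2-dioxaborolane | c1ccccc1/C=C/C(C)=C/C(CC)=C/C(C)=C/[C@H](C)/C=C(C)\B1OC(C)(C)C(C)(C)O1 | intermediate (not isolated)
18 | (2E,4Z,6S,7E,9E,11E,13E)-10-ethyl-2,4,6,8,12-pentamethyl-14-phenyltetradeca-2,4,7,9,11,13-hexaenoic acid | c1ccccc1/C=C/C(C)=C/C(CC)=C/C(C)=C/[C@H](C)/C=C(C)\C=C(/C)C(=O)O | intermediate (not isolated)
19 | (1R,3aR,4R,5S,7aS)-5-ethyl-1,3,4,7-tetramethyl-5-[(1E,3E)-2-methyl-4-phenylbuta-1,3-dien-1-yl]-3a,4,5,7a-tetrahydro-1H-indene-4-carboxylic acid (trans ring fusion; on one face the dienyl group, CO2H, H-3a and H-1; on the other face ethyl, the C4 methyl, H-7a and the C1 methyl) | CC[C@]1(/C=C(C)/C=C/c2ccccc2)C=C(C)[C@H]2[C@H](C)C=C(C)[C@@H]2[C@@]1(C)C(=O)O | target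

**Step count and risks**

Total step count: 9. Longest linear sequence: 9 (steps 1 to 9 from 1).

Most likely to fail, first: step 9. The borylation and coupling act on a hindered Z-alkenyl unit, the acid is unprotected, and the cyclisation must join two fully substituted carbons faster than a 1,5-hydrogen shift of the Z-dienoic acid. The fallback sets out from 14 and comes back at 19. Stille coupling of 14 with (E)-2-methyl-3-(tributylstannyl)prop-2-en-1-ol (Pd(PPh3)4, CuI, CsF, DMF, rt) gives (2E,4Z,6S,7E,9E,11E,13E)-10-ethyl-2,4,6,8,12-pentamethyl-14-phenyltetradeca-2,4,7,9,11,13-hexaen-1-ol F1. MnO2 (CH2Cl2, rt) gives (2E,4Z,6S,7E,9E,11E,13E)-10-ethyl-2,4,6,8,12-pentamethyl-14-phenyltetradeca-2,4,7,9,11,13-hexaenal F2. Its enal is a stronger dienophile than the acid, so the same intramolecular Diels–Alder reaction runs at rt to 40 °C and gives (1R,3aR,4R,5S,7aS)-5-ethyl-1,3,4,7-tetramethyl-5-[(1E,3E)-2-methyl-4-phenylbuta-1,3-dien-1-yl]-3a,4,5,7a-tetrahydro-1H-indene-4-carbaldehyde F3. NaClO2, NaH2PO4 and 2-methylbut-2-ene in t-BuOH/H2O oxidise F3 to 19.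

Second: step 8. Aldehyde 12 epimerises and conjugates easily, and Zhao olefinations often give modest yields. The fallback sets out from 12 and comes back at 18. Still–Gennari olefination of 12 with ethyl 2-[bis(2,2,2-trifluoroethoxy)phosphoryl]propanoate (KN(SiMe3)2, 18-crown-6, THF, −78 °C) gives ethyl (2Z,4S,5E,7E,9E,11E)-8-ethyl-2,4,6,10-tetramethyl-12-phenyldodeca-2,5,7,9,11-pentaenoate F4. i-Bu2AlH (CH2Cl2, −78 °C) gives (2Z,4S,5E,7E,9E,11E)-8-ethyl-2,4,6,10-tetramethyl-12-phenyldodeca-2,5,7,9,11-pentaen-1-ol F5, and MnO2 gives (2Z,4S,5E,7E,9E,11E)-8-ethyl-2,4,6,10-tetramethyl-12-phenyldodeca-2,5,7,9,11-pentaenal F6. Wittig reaction of F6 with the ylide from (1-carboxyethyl)triphenylphosphonium bromide and two equivalents of KOt-Bu (THF, 0 °C), then acidification, gives 18, which is cyclised to 19 under the final conditions of step 9.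

Third: step 5. Dienal 7 is hindered at the α-carbon, and the trienal product 8 can compete for the ylide. The fallback sets out from 7 and comes back at 8. Horner–Wadsworth–Emmons reaction of 7 with triethyl 2-phosphonopropanoate (NaH, THF, 0 °C) gives ethyl (2E,4E,6E,8S)-9-[(tert-butyldimethylsilyl)oxy]-4-ethyl-2,6,8-trimethylnona-2,4,6-trienoate F7, which cannot be homologated further. i-Bu2AlH (2.2 equiv, −78 °C) gives (2E,4E,6E,8S)-9-[(tert-butyldimethylsilyl)oxy]-4-ethyl-2,6,8-trimethylnona-2,4,6-trien-1-ol F8, and MnO2 (CH2Cl2, rt) gives 8.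

**Further compounds**

F1 | step 9 | (2E,4Z,6S,7E,9E,11E,13E)-10-ethyl-2,4,6,8,12-pentamethyl-14-phenyltetradeca-2,4,7,9,11,13-hexaen-1-ol | c1ccccc1/C=C/C(C)=C/C(CC)=C/C(C)=C/[C@H](C)/C=C(C)\C=C(/C)CO
F2 | step 9 | (2E,4Z,6S,7E,9E,11E,13E)-10-ethyl-2,4,6,8,12-pentamethyl-14-phenyltetradeca-2,4,7,9,11,13-hexaenal | c1ccccc1/C=C/C(C)=C/C(CC)=C/C(C)=C/[C@H](C)/C=C(C)\C=C(/C)C=O
F3 | step 9 | (1R,3aR,4R,5S,7aS)-5-ethyl-1,3,4,7-tetramethyl-5-[(1E,3E)-2-methyl-4-phenylbuta-1,3-dien-1-yl]-3a,4,5,7a-tetrahydro-1H-indene-4-carbaldehyde | CC[C@]1(/C=C(C)/C=C/c2ccccc2)C=C(C)[C@H]2[C@H](C)C=C(C)[C@@H]2[C@@]1(C)C=O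
F4 | step 8 | ethyl (2Z,4S,5E,7E,9E,11E)-8-ethyl-2,4,6,10-tetramethyl-12-phenyldodeca-2,5,7,9,11-pentaenoate | c1ccccc1/C=C/C(C)=C/C(CC)=C/C(C)=C/[C@H](C)/C=C(C)\C(=O)OCC
F5 | step 8 | (2Z,4S,5E,7E,9E,11E)-8-ethyl-2,4,6,10-tetramethyl-12-phenyldodeca-2,5,7,9,11-pentaen-1-ol | c1ccccc1/C=C/C(C)=C/C(CC)=C/C(C)=C/[C@H](C)/C=C(C)\CO
F6 | step 8 | (2Z,4S,5E,7E,9E,11E)-8-ethyl-2,4,6,10-tetramethyl-12-phenyldodeca-2,5,7,9,11-pentaenal | c1ccccc1/C=C/C(C)=C/C(CC)=C/C(C)=C/[C@H](C)/C=C(C)\C=O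
F7 | step 5 | ethyl (2E,4E,6E,8S)-9-[(tert-butyldimethylsilyl)oxy]-4-ethyl-2,6,8-trimethylnona-2,4,6-trienoate | CCOC(=O)/C(C)=C/C(CC)=C/C(C)=C/[C@H](C)CO[Si](C)(C)C(C)(C)C
F8 | step 5 | (2E,4E,6E,8S)-9-[(tert-butyldimethylsilyl)oxy]-4-ethyl-2,6,8-trimethylnona-2,4,6-trien-1-ol | OC/C(C)=C/C(CC)=C/C(C)=C/[C@H](C)CO[Si](C)(C)C(C)(C)C
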